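The route rests on opening ring C at the O1–C2 bond. This reveals an E-configured α-aryl chalcone whose C3 already bears the finished (R)-naringenin unit through C3–C8''. Its ring A presents two interchangeable ortho phenols, so either oxygen leads to the same product. A cinchona thiourea closes ring C by oxa-Michael addition. The catalyst fixes C2 and C3 relaxes to the trans arrangement, so one bond, one ring and two stereocentres arise in one operation. The precursor is built from an 8-allylflavanone through an α-aryl enal, an arylcerium addition and an oxidation. Its phenols are unmasked under acid, where premature closure is slow.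

Key step: step 13

**Labels:** The upper eriodictyol unit has ring A (benzo), ring B (catechol) and ring C (O1, C2, C3, C4). The lower naringenin unit has ring D (benzo, C5''–C8''), ring E (4-hydroxyphenyl) and ring F (O1'', C2'', C3'', C4'').

**Configuration read from the target SMILES:** C2 is R, C3 is S (trans, both aryl groups equatorial) and C2'' is R. The alkene of the chalcone precursor is E, with ring B trans to the C4 carbonyl.

**Design points:**
- The two ring A phenols travel as MOM ethers and are freed by acid, because closure of 2',6'-dihydroxychalcones runs through the phenoxide.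
- The para oxygen of ring A stays benzylated, so the most acidic phenol cannot tie up the amine of the catalyst.
- The alkene geometry is fixed at the enal stage.
- No hot amine or Lewis acid step is run next to ring F.

**Assumption:** (R)-MeO-F12-BIPHEP in step 5 is taken to give the drawn centre; if the sense proves opposite, the mirror-image ligand is used with no other change. In step 13, the thiourea pseudo-enantiomer is chosen so that C2 is formed as drawn.

## Route

Step 1
Reactants: 1 2,4,6-trihydroxyacetophenone
Product: 2 1-[2,4-bis(benzyloxy)-6-hydroxyphenyl]ethanone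
Conditions: BnBr (2.1 equiv), K2CO3, DMF, rt to 50 °C
Reagents that add atoms: benzyl bromide, BrCc1ccccc1
Why: Williamson etherification in which the last phenol, held in a hydrogen bond to the acetyl carbonyl, is the least nucleophilic and stays free when two equivalents of halide are used.

Step 2
Reactants: 2 1-[2,4-bis(benzyloxy)-6-hydroxyphenyl]ethanone
Product: 3 1-[2-(allyloxy)-4,6-bis(benzyloxy)phenyl]ethanone
Conditions: allyl bromide, K2CO3, DMF, 60 °C
Reagents that add atoms: allyl bromide, C=CCBr
Why: Williamson etherification of the remaining chelated phenol, which needs only gentle heating with a reactive allylic halide.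

Step 3
Reactants: 3 1-[2-(allyloxy)-4,6-bis(benzyloxy)phenyl]ethanone
Product: 4 1-[3-allyl-4,6-bis(benzyloxy)-2-hydroxyphenyl]ethanone
Conditions: PhNEt2, 200 °C
Reagents that add atoms: none
Why: Aromatic Claisen rearrangement, in which the [3,3] shift delivers the allyl group to the only ortho carbon that bears hydrogen and tautomerisation restores the phenol, so the crowded bond at the future C8'' is made intramolecularly.

Step 4
Reactants: 4 1-[3-allyl-4,6-bis(benzyloxy)-2-hydroxyphenyl]ethanone
Product: 6 8-allyl-5,7-bis(benzyloxy)-4H-chromen-4-one, via enaminone 5 (not isolated)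
Conditions: Me2NCH(OMe)2, toluene, 100 °C; concentrate; AcOH, 80 °C
Reagents that add atoms: N,N-dimethylformamide dimethyl acetal, COC(OC)N(C)C
Why: Enaminone route to chromones, in which the acetyl methyl condenses with the amide acetal and, under acid, the phenol adds to the β-carbon and dimethylamine is expelled, conditions that benzyl ethers and the allyl group tolerate.

Step 5
Reactants: 6 8-allyl-5,7-bis(benzyloxy)-4H-chromen-4-one; 7 4-benzyloxyphenylboronic acid
Product: 8 (2R)-8-allyl-5,7-bis(benzyloxy)-2-[4-(benzyloxy)phenyl]chroman-4-one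
Conditions: [Rh(OH)(cod)]2 (1.5 mol%), (R)-MeO-F12-BIPHEP (3.3 mol%), 7 (2 equiv), toluene/H2O, 25 °C
Reagents that add atoms: none
Why: Hayashi–Miyaura asymmetric 1,4-addition, established for chromones, in which the aryl-rhodium species inserts C2''=C3'' on the face left open by the electron-poor atropisomeric diphosphine and so sets C2'' as R, while the base-free medium keeps ring F closed and the isolated allyl alkene is not an acceptor.

Step 6
Reactants: 8 (2R)-8-allyl-5,7-bis(benzyloxy)-2-[4-(benzyloxy)phenyl]chroman-4-one
Product: 10 2-[(2R)-5,7-bis(benzyloxy)-2-(4-benzyloxyphenyl)-4-oxochroman-8-yl]acetaldehyde, via diol 9 (not isolated)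
Conditions: OsO4 (2 mol%), NaIO4 (4 equiv), 2,6-lutidine, dioxane/H2O, rt
Reagents that add atoms: sodium periodate, [Na+].[O-]I(=O)(=O)=O; water, O
Why: Lemieux–Johnson oxidation, in which the terminal alkene is the only site for osmylation, periodate cleaves the diol in the flask, and lutidine keeps the medium near neutral so that neither the arylacetaldehyde nor C2'' suffers.

Step 7
Reactants: 10 2-[(2R)-5,7-bis(benzyloxy)-2-(4-benzyloxyphenyl)-4-oxochroman-8-yl]acetaldehyde; 11 3,4-dibenzyloxybenzaldehyde
Product: 12 (E)-3-[3,4-bis(benzyloxy)phenyl]-2-[(2R)-5,7-bis(benzyloxy)-2-(4-benzyloxyphenyl)-4-oxochroman-8-yl]prop-2-enal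
Conditions: 11 (2 equiv), pyrrolidine (30 mol%), AcOH (30 mol%), 4 Å MS, CH2Cl2, rt, slow addition of 10
Reagents that add atoms: none
Why: Amine-catalysed crossed aldol condensation, in which only 10 can form an enamine, the non-enolisable 11 is the acceptor in excess, loss of water gives the thermodynamically preferred E-2,3-diarylpropenal, and the buffered catalyst is too weak a base to enolise the deactivated C4'' ketone, so C2'' is retained.

Step 8
Reactants: 13 phloroglucinol
Product: 14 3,5-bis(methoxymethoxy)phenol
Conditions: MOMCl (2 equiv), K2CO3, acetone, 0 °C to rt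
Reagents that add atoms: chloromethyl methyl ether, COCCl
Why: Williamson-type O-alkylation with a hard electrophile avoids C-alkylation, and the threefold symmetry of phloroglucinol makes the bis-ether a single compound that chromatography separates from the mono- and tris-ethers.

Step 9
Reactants: 14 3,5-bis(methoxymethoxy)phenol
Product: 15 1-(benzyloxy)-3,5-bis(methoxymethoxy)benzene
Conditions: BnBr, K2CO3, DMF, rt
Reagents that add atoms: benzyl bromide, BrCc1ccccc1
Why: Williamson etherification of the single remaining phenol.

Step 10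
Reactants: 15 1-(benzyloxy)-3,5-bis(methoxymethoxy)benzene; 12 (E)-3-[3,4-bis(benzyloxy)phenyl]-2-[(2R)-5,7-bis(benzyloxy)-2-(4-benzyloxyphenyl)-4-oxochroman-8-yl]prop-2-enal
Product: 18 (E)-1-[4-(benzyloxy)-2,6-bis(methoxymethoxy)phenyl]-3-[3,4-bis(benzyloxy)phenyl]-2-[(2R)-5,7-bis(benzyloxy)-2-(4-benzyloxyphenyl)-4-oxochroman-8-yl]prop-2-en-1-ol (both carbinol epimers), via aryllithium 16 (not isolated), via arylcerium dichloride 17 (not isolated)
Conditions: 15 (1.3 equiv), n-BuLi, THF, 0 °C; anhydrous CeCl3, −78 °C; 12, THF, −78 °C; pH 7 buffer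
Reagents that add atoms: none
Why: Directed ortho-metalation occurs at the carbon flanked by both chelating OMOM groups, and the derived organocerium reagent, nucleophilic but barely basic, adds 1,2 to the non-enolisable enal much faster than it can attack or enolise the hindered, electron-rich C4'' ketone, while the new carbinol centre is erased in the next step.

Step 11
Reactants: 18 the allylic alcohol of step 10
Product: 19 (E)-1-[4-(benzyloxy)-2,6-bis(methoxymethoxy)phenyl]-3-[3,4-bis(benzyloxy)phenyl]-2-[(2R)-5,7-bis(benzyloxy)-2-(4-benzyloxyphenyl)-4-oxochroman-8-yl]prop-2-en-1-one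
Conditions: Dess–Martin periodinane, pyridine, CH2Cl2, 0 °C to rt
Reagents that add atoms: none
Why: Dess–Martin oxidation under pyridine buffering turns the acid-sensitive, doubly activated alcohol into the enone without touching the alkene geometry or C2''.

Step 12
Reactants: 19 the bis-MOM α-aryl chalcone of step 11
Product: 20 (E)-1-[4-(benzyloxy)-2,6-dihydroxyphenyl]-3-[3,4-bis(benzyloxy)phenyl]-2-[(2R)-5,7-bis(benzyloxy)-2-(4-benzyloxyphenyl)-4-oxochroman-8-yl]prop-2-en-1-one
Conditions: HCl (cat., 1.25 M in MeOH), MeOH/THF, 0 °C to rt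
Reagents that add atoms: none
Why: Acid-catalysed acetal exchange removes both MOM groups, helped by the neighbouring carbonyl, and leaves benzyl ethers intact, and because ring closure of 2',6'-dihydroxychalcones needs the phenoxide, the open chalcone should be isolable from acidic medium.

Step 13
Reactants: 20 the 2',6'-dihydroxy α-aryl chalcone of step 12
Product: 22 (2R,3S)-7-(benzyloxy)-2-[3,4-bis(benzyloxy)phenyl]-3-[(2R)-5,7-bis(benzyloxy)-2-(4-benzyloxyphenyl)-4-oxochroman-8-yl]-5-hydroxychroman-4-one, via enol 21 (not isolated)
Conditions: cinchona thiourea of the sense that gives 2R in 22, 1-[3,5-bis(trifluoromethyl)phenyl]-3-(9-deoxy-epi-quinidin-9-yl)thiourea or 1-[3,5-bis(trifluoromethyl)phenyl]-3-(9-deoxy-epi-quinin-9-yl)thiourea (15 mol%), toluene, −25 °C; cold filtration through silica at full conversion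
Reagents that add atoms: none
Why: Proposed new method: the quinuclidine nitrogen deprotonates one ring A phenol while the thiourea N–H pair binds the C4 carbonyl, which the other phenol also polarises by hydrogen bonding, and the phenoxide adds to C2 to give enol 21, which tautomerises to the ketone. The closest known reaction type is the cinchona-thiourea-catalysed intramolecular oxa-Michael cyclisation of 2'-hydroxychalcone-type enones to flavanones; achiral amines are known to close α-aryl-2'-hydroxychalcones to trans-2,3-diarylchroman-4-ones, so the α-aryl group, twisted out of conjugation, should not block addition, and what is new is asymmetric catalysis on such an enone. Ring C closes in the 6-endo-trig mode. C2 (R) is set by the catalyst, which shields one face of the E-alkene, because C2'' lies five bonds away and gives no useful bias. C3 (S) is set afterwards by reversible enolisation, which drains any cis isomer into the trans form with both aryl groups equatorial. The step needs site selectivity among oxygens and face selectivity at C2: the first is secured because the two free phenols are exchanged by rotation of ring A and every other phenol is benzylated, and the second rests on the catalyst, the low temperature and a prompt stop that keeps ring reopening from eroding C2.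

Step 14
Reactants: 22 the hexabenzyl ether of step 13
Product: 23 (2R,3S)-2-(3,4-dihydroxyphenyl)-3-[(2R)-5,7-dihydroxy-2-(4-hydroxyphenyl)-4-oxochroman-8-yl]-5,7-dihydroxychroman-4-one
Conditions: H2 (1 atm), Pd/C (10 wt%), EtOAc/MeOH, rt
Reagents that add atoms: none
Why: Catalytic hydrogenolysis cleaves the six primary aryl benzyl ethers far faster than the hindered cyclic C2–O1 and C2''–O1'' bonds, and the neutral medium at room temperature gives no path for epimerisation of the three stereocentres.

## Compound list

1 | 2,4,6-trihydroxyacetophenone | CC(=O)c1c(O)cc(O)cc1O | starting material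
2 | 1-[2,4-bis(benzyloxy)-6-hydroxyphenyl]ethanone | CC(=O)c1c(O)cc(OCc2ccccc2)cc1OCc1ccccc1 | intermediate
3 | 1-[2-(allyloxy)-4,6-bis(benzyloxy)phenyl]ethanone | CC(=O)c1c(OCC=C)cc(OCc2ccccc2)cc1OCc1ccccc1 | intermediate
4 | 1-[3-allyl-4,6-bis(benzyloxy)-2-hydroxyphenyl]ethanone | CC(=O)c1c(O)c(CC=C)c(OCc2ccccc2)cc1OCc1ccccc1 | intermediate
5 | (E)-1-[3-allyl-4,6-bis(benzyloxy)-2-hydroxyphenyl]-3-(dimethylamino)prop-2-en-1-one | CN(C)/C=C/C(=O)c1c(O)c(CC=C)c(OCc2ccccc2)cc1OCc1ccccc1 | intermediate
6 | 8-allyl-5,7-bis(benzyloxy)-4H-chromen-4-one | O=c1ccoc2c(CC=C)c(OCc3ccccc3)cc(OCc3ccccc3)c12 | intermediate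
7 | 4-benzyloxyphenylboronic acid | OB(O)c1ccc(OCc2ccccc2)cc1 | starting material
8 | (2R)-8-allyl-5,7-bis(benzyloxy)-2-[4-(benzyloxy)phenyl]chroman-4-one | O=C1C[C@H](c2ccc(OCc9ccccc9)cc2)Oc2c1c(OCc9ccccc9)cc(OCc9ccccc9)c2CC=C | intermediate
9 | (2R)-5,7-bis(benzyloxy)-2-[4-(benzyloxy)phenyl]-8-(2,3-dihydroxypropyl)chroman-4-one (both carbinol epimers) | O=C1C[C@H](c2ccc(OCc9ccccc9)cc2)Oc2c1c(OCc9ccccc9)cc(OCc9ccccc9)c2CC(O)CO | intermediate
10 | 2-[(2R)-5,7-bis(benzyloxy)-2-(4-benzyloxyphenyl)-4-oxochroman-8-yl]acetaldehyde | O=C1C[C@H](c2ccc(OCc9ccccc9)cc2)Oc2c1c(OCc9ccccc9)cc(OCc9ccccc9)c2CC=O | intermediate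
11 | 3,4-dibenzyloxybenzaldehyde | O=Cc1ccc(OCc2ccccc2)c(OCc2ccccc2)c1 | starting material
12 | (E)-α-aryl enal, ring B trans to the formyl group | O=C1C[C@H](c2ccc(OCc9ccccc9)cc2)Oc2c1c(OCc9ccccc9)cc(OCc9ccccc9)c2/C(=C\c1ccc(OCc9ccccc9)c(OCc9ccccc9)c1)C=O | intermediate
13 | phloroglucinol | Oc1cc(O)cc(O)c1 | starting material
14 | 3,5-bis(methoxymethoxy)phenol | COCOc1cc(O)cc(OCOC)c1 | intermediate
15 | 1-(benzyloxy)-3,5-bis(methoxymethoxy)benzene | COCOc1cc(OCc2ccccc2)cc(OCOC)c1 | intermediate
16 | 4-(benzyloxy)-2,6-bis(methoxymethoxy)phenyllithium | [Li]c1c(OCOC)cc(OCc2ccccc2)cc1OCOC | intermediate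
17 | 4-(benzyloxy)-2,6-bis(methoxymethoxy)phenylcerium dichloride | Cl[Ce](Cl)c1c(OCOC)cc(OCc2ccccc2)cc1OCOC | intermediate
18 | (E)-allylic alcohol from 17 and 12 (both carbinol epimers) | O=C1C[C@H](c2ccc(OCc9ccccc9)cc2)Oc2c1c(OCc9ccccc9)cc(OCc9ccccc9)c2/C(=C\c1ccc(OCc9ccccc9)c(OCc9ccccc9)c1)C(O)c1c(OCOC)cc(OCc9ccccc9)cc1OCOC | intermediate
19 | (E)-α-[(R)-naringenin-8-yl]chalcone, hexabenzyl ether, 2',6'-bis-MOM ether | O=C1C[C@H](c2ccc(OCc9ccccc9)cc2)Oc2c1c(OCc9ccccc9)cc(OCc9ccccc9)c2/C(=C\c1ccc(OCc9ccccc9)c(OCc9ccccc9)c1)C(=O)c1c(OCOC)cc(OCc9ccccc9)cc1OCOC | intermediate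
20 | (E)-α-[(R)-naringenin-8-yl]-2',6'-dihydroxychalcone, hexabenzyl ether (key-step precursor) | O=C1C[C@H](c2ccc(OCc9ccccc9)cc2)Oc2c1c(OCc9ccccc9)cc(OCc9ccccc9)c2/C(=C\c1ccc(OCc9ccccc9)c(OCc9ccccc9)c1)C(=O)c1c(O)cc(OCc9ccccc9)cc1O | intermediate
21 | enol tautomer of 22 (2H-chromene-4,5-diol, C2 arranged in space as in 22) | O=C1C[C@H](c2ccc(OCc9ccccc9)cc2)Oc2c1c(OCc9ccccc9)cc(OCc9ccccc9)c2C1=C(O)c2c(O)cc(OCc9ccccc9)cc2O[C@H]1c1ccc(OCc9ccccc9)c(OCc9ccccc9)c1 | intermediate
22 | (2R,3S,2''R)-hexabenzyl ether of the target with free 5-hydroxyl (key-step product) | O=C1C[C@H](c2ccc(OCc9ccccc9)cc2)Oc2c1c(OCc9ccccc9)cc(OCc9ccccc9)c2[C@@H]1C(=O)c2c(O)cc(OCc9ccccc9)cc2O[C@H]1c1ccc(OCc9ccccc9)c(OCc9ccccc9)c1 | intermediate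
23 | (2R,3S,2''R)-eriodictyol-(3→8'')-naringenin, CNP0105436.3 | O=C1C[C@H](c2ccc(O)cc2)Oc2c1c(O)cc(O)c2[C@@H]1C(=O)c2c(O)cc(O)cc2O[C@H]1c1ccc(O)c(O)c1 | target

## Step count

Total step count: 14.
Longest linear sequence: 12 (steps 1–7 and 10–14). Steps 8 and 9 form the ring A branch.

## Steps most likely to fail

1. **Step 13.**
   - *What may go wrong:* The catalyst may discriminate poorly between the two faces of an enone that offers only one carbonyl for binding. Crowding at C3 may slow the addition so far that warming is needed, and reversible ring opening would then wear down the configuration at C2. Slow rotation about C3–C8'' could also create two rotamer populations that respond differently to the catalyst.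
   - *Fallback, by known chemistry:* Setting out from 20, ring C is closed with an achiral tertiary amine (DABCO, CH2Cl2, rt). This is the established amine-promoted cyclisation of α-aryl-2'-hydroxychalcones to trans-2,3-diarylchroman-4-ones. Because C2'' is already fixed, the two trans products are diastereomers, 22 and the (2S,3R,2''R)-diastereomer F1, and chromatography separates them. F1 is returned to the same amine at a higher temperature, where retro-addition passes back through 20 and re-equilibrates the pair. The route is rejoined at 22.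

2. **Step 7.**
   - *What may go wrong:* The arylacetaldehyde may condense with itself or enolise and oxidise. The electron-rich aromatic aldehyde may also react too slowly with a hindered enamine.
   - *Fallback:* Setting out from 10, silylation (TMSOTf, Et3N, CH2Cl2, −20 °C) gives the trimethylsilyl enol ether F2. A Mukaiyama aldol addition to 11 (BF3·OEt2, CH2Cl2, −78 °C) gives the β-hydroxy aldehyde F3. Catalytic p-TsOH in toluene at rt then removes water to give the E-enal. This replaces amine catalysis by a directed, Lewis-acid-mediated aldol in which donor and acceptor roles are fixed beforehand. The route is rejoined at 12.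

3. **Step 10.**
   - *What may go wrong:* Residual basicity of the organometallic may deprotonate C3'' and open ring F, with loss of integrity at C2''. Metalation may also stray to the ring carbon next to the benzyloxy group.
   - *Fallback:* Setting out from 15, the lithiation is repeated and 16 is quenched with I2 to give 5-(benzyloxy)-2-iodo-1,3-bis(methoxymethoxy)benzene F4. F4 is purified, so its regiochemistry is settled before the union. A Nozaki–Hiyama–Kishi coupling with 12 (CrCl2, NiCl2 cat., DMF, rt) then adds a non-basic, aldehyde-selective arylchromium species to the enal. The route is rejoined at 18.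

Further compounds
F1 | step 13 | (2S,3R,2''R)-diastereomer of 22 | O=C1C[C@H](c2ccc(OCc9ccccc9)cc2)Oc2c1c(OCc9ccccc9)cc(OCc9ccccc9)c2[C@H]1C(=O)c2c(O)cc(OCc9ccccc9)cc2O[C@@H]1c1ccc(OCc9ccccc9)c(OCc9ccccc9)c1
F2 | step 7 | trimethylsilyl enol ether of 10 (alkene geometry not defined) | O=C1C[C@H](c2ccc(OCc9ccccc9)cc2)Oc2c1c(OCc9ccccc9)cc(OCc9ccccc9)c2C=CO[Si](C)(C)C
F3 | step 7 | β-hydroxy aldehyde from F2 and 11 (diastereomer mixture at the two new centres) | O=C1C[C@H](c2ccc(OCc9ccccc9)cc2)Oc2c1c(OCc9ccccc9)cc(OCc9ccccc9)c2C(C=O)C(O)c1ccc(OCc9ccccc9)c(OCc9ccccc9)c1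
F4 | step 10 | 5-(benzyloxy)-2-iodo-1,3-bis(methoxymethoxy)benzene | COCOc1cc(OCc2ccccc2)cc(OCOC)c1I
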